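The trap here is to read a flat curve as an equilibrium. Substrate opens reversibly to the open intermediate; partner becomes the second intermediate, two of which give the homo product, while one with the open intermediate gives target, which interconverts with its isomer.

| setting | green | blue | flask |
|---|---|---|---|
| substrate | 0.043 M | 0.043 M | 0.043 M |
| partner | 0.058 M | 0.13 M | 0.0860 M |
| remark | run made earlier | run made earlier |  |
| time |  |  | 10 h |

| run | time / h | target / % | isomer of the product / % |
|---|---|---|---|
| green | 0.667 | 6.2 | 9.5 |
| green | 2.00 | 15.2 | 24.7 |
| green | 4.00 | 16.7 | 29.3 |
| green | 6.00 | 15.4 | 31.1 |
| green | 8.00 | 17.0 | 33.4 |
| blue | 0.667 | 11.6 | 14.0 |
| blue | 1.33 | 17.4 | 31.3 |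
| blue | 2.50 | 22.4 | 40.2 |
| blue | 4.00 | 22.5 | 42.2 |
| blue | 8.00 | 23.6 | 42.3 |

(readings scatter by 1 percentage point)

- the state of affairs at 10 h: stopped, and by what, or still going (it is still moving / all of the substrate has reacted / forward and back rates have come level / the partner has run out first)
- amount of target at 10 h, in percent of the substrate charged
- amount of isomer of the product at 10 h, in percent of the substrate charged
- amount of open intermediate at 10 h, in percent of the substrate charged

- candidate steps: substrate <-> open intermediate; 2 second intermediate -> homo product; partner -> second intermediate; target <-> isomer of the product; open intermediate + second intermediate -> target
- the reaction counts as stopped when no species that holds the substrate changes by six tenths of a point or more over the second half of the time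

Is the plateau an equilibrium? No: the step to target is written one way, and target plus isomer reads 50.4% at the last reading of the green run and higher, 65.9%, at the last reading of the blue run, so the level follows the partner.

But this flask charges twice as much partner as substrate; how can partner be the limiting reagent? In the blue run the products hold 0.0283 M against 0.13 M of partner charged, so any partner used beyond that amount has to go another way, and the homo product is the candidate step for it.

Which rate do you integrate? Let W be substrate plus open intermediate, with a fixed share open, falling pseudo-first-order in second intermediate J. If J balances feed from partner B against pairwise loss, J goes as the root of B. B decays exponentially, so the time integral of J, taken until B has decayed away, is proportional to the root of the partner charge. Hence the depletion number L, the logarithm of substrate charged over W left, with W left being the charge less target and isomer, should follow that root.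

Does it? L reads 0.701 in the green run and 1.08 in the blue run, a ratio of 1.54 against 1.50 for the roots.

Your flask? Scaling both runs and averaging gives L = 0.864, so W = 42.1% and the products make 57.9%. With isomer over target read as 1.88, I commit to target 20.1%, isomer 37.8%, stopped, with partner limiting. Neither run reads substrate or open intermediate, so I have W but no split of it, and I give no figure for open intermediate.

The forecast says the partner has run out first, with target 20%, isomer 37%, below mine, and open intermediate 8%, holding that “the reaction stops because the partner is used up”.

The flask stands thus at 10 h: the partner has run out first, with target 20.4%, isomer 37.5%, open intermediate 33.1%.

    substrate ⇌ open intermediate (K = 3.70, k = 0.0345 min⁻¹)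
    2 second intermediate → homo product (k = 1.45 M⁻¹ min⁻¹)
    partner → second intermediate (k = 0.0346 min⁻¹)
    target ⇌ isomer of the product (K = 1.84, k = 0.232 min⁻¹)
    open intermediate + second intermediate → target (k = 0.879 M⁻¹ min⁻¹)

At 10 h this flask has partner at 0%, and substrate 8.95% plus open intermediate makes W = 42.0%, against my 42.1%. Take the neighbouring flask with 0.34 M of partner and everything else unchanged. Scaling by the root of the charge gives L = 1.72, so W should be 17.9%. That flask holds substrate 3.49% and open intermediate 12.9%, so W = 16.4%, with target 29.5% and isomer 54.2%.

The readings are simulated for substances that don't exist; the scatter is artificial.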